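## The problem

Compound 32 is a monocyclic lobane-type (prenylated elemane) diterpenoid: a cyclohexane in which C1 is quaternary (methyl, vinyl), C2 carries an isopropenyl group and C4 carries an eight-carbon chain, numbered here C7 (olefinic carbon on the ring), C8 (acetoxymethyl carbon on C7), C9 (=CH), C10 (CH2), C11 (secondary carbinol) and C12 (tertiary carbinol with two methyls). No rings are fused, so the tasks are the contiguous C1/C2 pair, the attachment of the chain at C4, and the trisubstituted C7=C9 olefin, in which C8 must be cis to C10 (Z). The stereocentres are C1 (R), C2 (R), C4 (S) and C11 (S); neither C1 nor C2 can be corrected by equilibration, so they must be set together in one stereospecific C–C bond formation, after which they fix a chair with isopropenyl and vinyl equatorial and the C1 methyl axial. C4 is 1,3 to C2 and its substituent is equatorial, cis to the isopropenyl group, so C2 can control C4 by equilibration if C4 is made acidic at some stage, whereas C11 is too far from the ring for any relay and has to be bought or set by a reagent. The vinyl group and the two 1,1-disubstituted alkenes rule out hydrogenation, hydroboration, strong electrophiles and strong acids, and the acyclic precursors contain a 3,4-disubstituted hexa-1,5-diene that can undergo Cope rearrangement on heating. The allylic acetate (sensitive to base and to zerovalent palladium) and the 1,2-diol (sensitive to acid) should therefore appear last. The feature that opens the key step is that C4 is a methine between the methylenes C3 and C5 and is bonded to C7, which can be carried as a carboxyl carbon. C4 can then be the α-carbon of an acetate ester, alkylated by both ends of a C5–C6–C1–C2–C3 bis-electrophile, and afterwards it is the only epimerisable centre of the ring.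

## Retrosynthesis

**C8–O and protecting group.** Target 32 is traced to its C12 triethylsilyl ether 31, and 31 to the allylic diol 30 by cutting the acetate C–O bond. Diol 30 comes from reduction of the 5,6-dihydropyran-2-one 29, in which the C8–O11 acyl bond holds C8 and C10 on the same side of the olefin. A ring-locked olefin is preferred to any olefination of a hindered ring ketone, because the geometry is then a consequence of ring size. The forward steps are a 1,2-reduction, one selective acylation of a primary over a hindered secondary alcohol, and a fluoride deprotection.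

**C7–C8.** Lactone 29 is cut at C7–C8 to carbon monoxide and the (Z)-vinyl iodide 28. The iodide is traced through the O-silylated iodide 27 and the cyclic siloxane 26 to the homopropargylic alcohol 24, whose dimethylsilyl ether 25 delivers silicon to C7 by a tethered trans-hydrosilylation. The C11 oxygen thus does three jobs: it directs silicon to the distal alkyne carbon, enforces trans addition through a six-membered ring, and later captures the acyl-palladium. An untethered hydrometalation would have no reliable regiochemical bias at a ring-substituted alkyne.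

**C9–C10 and C7–C9.** Alcohol 24 is cut at C9–C10 into the lithium acetylide 23 and the (S)-epoxide 22. The epoxide is opened at its methylene, so C11 is carried unchanged from methyl (2S)-oxirane-2-carboxylate 20 by way of the epoxy alcohol 21. The acetylide comes from the dibromoalkene 19, which is the one-carbon homologue of aldehyde 18 and hence of ester 17. This cut is convergent and places the only remote stereocentre in a chiral-pool fragment. A dihydroxylation of a prenyl side chain would instead have to distinguish four olefins.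

**C3–C4 and C4–C5 (key).** Ester 17 is cut at both bonds to C4, giving tert-butyl acetate 13 and the diiodide 12, via enolate 14, iodo ester 15 and the epimer mixture 16. Against a Diels–Alder or an annulation on a bought ring, this cut keeps C1 and C2 in an acyclic fragment where a sigmatropic reaction can set them. It also places C4 at the ester oxidation level needed for the chain, and leaves C4 as the only centre that base can touch. The precursor is an acyclic C10 diene diiodide with two stereocentres. The forward step must achieve ring closure rather than a second intermolecular alkylation, substitution rather than elimination, and an equatorial ester after equilibration.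

**Functional-group changes.** Diiodide 12 comes from diol 11, which comes from silyl ether alcohol 10 and the acid 9 by reduction and desilylation. These three steps are the price of carrying the two electrophilic carbons at different oxidation levels through the rearrangement.

**C1–C2.** Acid 9 is cut at the C1–C2 bond by an Ireland–Claisen transform to the allylic ester 7, via the boron ketene acetal 8. A chair transition state translates olefin and enolate geometry into the C1/C2 relationship, and a chiral boron substituent supplies the absolute sense. No other acyclic method makes a quaternary centre next to a tertiary one with this predictability. The precursor is an achiral ester.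

**Ester and olefin.** Ester 7 is cut at the acyl C–O bond to 3-methylbut-3-enoic acid 6 and the (E)-allylic alcohol 5. Alcohol 5 comes from the silyl ether 2 of but-3-yn-1-ol 1 by methylalumination and hydroxymethylation, via alane 3 and alanate 4. The syn carbometalation fixes the E geometry that the Claisen step needs.

## Roads not taken

Alternative 1: The ring is bought and the C2–isopropenyl and C1–CH2 bonds are cut. In the forward step isopropenylmagnesium bromide A3 adds to 2-methylcyclohex-2-en-1-one A2 under CuBr·SMe2 with a chiral diphosphine, and the resulting enolate is alkylated in the same flask with methyl bromoacetate A4 to give keto ester A1.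
- Merits: C1 and C2 arise in one catalytic operation from the commodity enone A2, where the chosen plan spends four steps and a stoichiometric chiral boron reagent. In this respect the alternative is clearly better.
- Weak points: the carbonyl of A1 sits on C6, not on C4. The chain would have to enter through enone formation and a conjugate addition at C4 of uncertain facial sense, followed by deoxygenation at C6 beside three alkenes. The ester arm of A1 must also be cut down to a vinyl group.
- Further concerns: addition of the alkenyl Grignard reagent A3 to the α-substituted enone A2, and alkylation of the resulting magnesium enolate by A4 at a carbon that becomes quaternary, are both demanding.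
- Comparison: the chosen plan sets against the catalytic advantage that C4 is formed directly at the right oxidation level with its substituent in place, and that nothing has to be removed from the ring.

Alternative 2: The ring is cut at C1–C6 and C2–C3. A Diels–Alder reaction of tert-butyl(buta-1,3-dien-2-yloxy)dimethylsilane A6 with ethyl (2E)-3-methyl-4-oxobut-2-enoate A7 is promoted by the HNTf2-activated oxazaborolidine from (R)-α,α-diphenylprolinol and o-tolylboronic acid, and gives cyclohexene A5.
- Merits: the ring, C1 and C2 come in one catalytic step from the two small achiral partners A6 and A7, and C4 already carries oxygen. On convergence and on atom count to the ring this road is at least as good as the chosen one.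
- Weak points: A5 holds three carbonyl-level groups that must each be changed separately: formyl to vinyl, ester to isopropenyl by way of an epimerisable methyl ketone at C2, and the C4 ketone to a one-carbon-homologated aldehyde.
- Stereochemical cost: C4 would then be equilibrated at the aldehyde stage, where the equatorial preference is smaller than for an ester.
- Comparison: the chosen plan carries the isopropenyl and vinyl groups intact from the first C–C bond formation and equilibrates C4 as a tert-butyl ester. It pays with a longer acyclic prelude.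

Alternative 3: The chain is cut at C10–C11 and at the lactone C–O bond. A vinylogous Mukaiyama aldol of the ring-bearing silyl dienolate A9 with 2-methyl-2-[(triethylsilyl)oxy]propanal A10 under Ti(O-i-Pr)4 with (S)-BINOL, followed by lactonisation, gives A8, which is the same compound as lactone 29 of the chosen route.
- Merits: C11 is set by a catalyst and the Z-olefin is locked in one step, where the chosen route needs four steps (13 to 16) from dibromoalkene 19. For the end game alone this is the shorter road.
- Weak points: A9 is an α-branched dienolate bearing a bulky ring and A10 is an aldehyde with a quaternary α-carbon, a pairing in which γ-selectivity and enantioselectivity are least assured. C11 would form remote from three existing stereocentres, so a minor diastereomer could be hard to remove.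
- Further cost: A9 carries a four-carbon dienolate on C4, two carbons more than ester 17 delivers, so the saving is partly spent on homologation. The alternative is also only an end game and still needs a synthesis of the ring.
- Comparison: the chosen plan uses stereospecific events throughout the chain (epoxide opening at the methylene, mechanism-defined trans-hydrosilylation, retentive iodination and carbonylation) and a chiral-pool C11.

Key step: step 8

Assumption: the (4S,5S)-bromoborane of step 4 is taken to lead to the (2R,3R) acid 9; if the first batch shows the opposite sense, the (4R,5R)-reagent is used with no other change.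

Assumption: the tert-butyl ester equilibrium in step 8 lies on the side of the equatorial epimer by about the conformational preference of an alkoxycarbonyl group, so a minor axial share that is separated and returned to the equilibration is expected.

## Route

Step 1
Reactants: 1 but-3-yn-1-ol
Product: 2 tert-butyl(but-3-yn-1-yloxy)diphenylsilane
Conditions: t-BuPh2SiCl, imidazole, CH2Cl2, 0 °C → rt
Reagents that add atoms: tert-butyl(chloro)diphenylsilane, CC(C)(C)[Si](Cl)(c1ccccc1)c1ccccc1
Why: Standard silylation of a primary alcohol; the tert-butyldiphenylsilyl ether is chosen because it should tolerate Me3Al, the bromoborane of step 4 and LiAlH4.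

Step 2
Reactants: 2 tert-butyl(but-3-yn-1-yloxy)diphenylsilane
Product: 5 (2E)-5-[(tert-butyldiphenylsilyl)oxy]-3-methylpent-2-en-1-ol, via alkenyldimethylalane 3 (not isolated), via lithium alkenylalanate 4 (not isolated)
Conditions: Me3Al, Cp2ZrCl2 (cat.), CH2Cl2, 0 °C → rt; n-BuLi, THF, −78 °C; (CH2O)n, −78 °C → rt
Reagents that add atoms: trimethylaluminium, C[Al](C)C; paraformaldehyde (as formaldehyde), C=O
Why: Negishi Cp2ZrCl2-catalysed carboalumination adds methyl and aluminium syn across the terminal alkyne with methyl on the internal carbon, and the alanate is hydroxymethylated with retention. Methyl and CH2OH therefore end cis, which is the E olefin.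

Step 3
Reactants: 5 (2E)-5-[(tert-butyldiphenylsilyl)oxy]-3-methylpent-2-en-1-ol; 6 3-methylbut-3-enoic acid
Product: 7 (2E)-5-[(tert-butyldiphenylsilyl)oxy]-3-methylpent-2-en-1-yl 3-methylbut-3-enoate
Conditions: DCC, DMAP (cat.), CH2Cl2, 0 °C
Reagents that add atoms: none
Why: Steglich esterification of a primary allylic alcohol; low temperature and little DMAP should keep the β,γ-unsaturated acid out of conjugation, and any conjugated ester would in any case give the same dienolate in step 4.

Step 4
Reactants: 7 (2E)-5-[(tert-butyldiphenylsilyl)oxy]-3-methylpent-2-en-1-yl 3-methylbut-3-enoate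
Product: 9 (2R,3R)-3-{2-[(tert-butyldiphenylsilyl)oxy]ethyl}-3-methyl-2-(prop-1-en-2-yl)pent-4-enoic acid, via boron ketene acetal 8 (not isolated)
Conditions: (4S,5S)-2-bromo-1,3-bis{[3,5-bis(trifluoromethyl)phenyl]sulfonyl}-4,5-diphenyl-1,3,2-diazaborolidine, Et3N, toluene/hexane, −78 °C, then 4 °C → rt; aq. work-up
Reagents that add atoms: none
Why: Enantioselective Ireland–Claisen rearrangement of a chiral boron ketene acetal: Et3N in toluene/hexane is the combination that gives the E(O) boron enolate, here with the isopropenyl group cis to the allyloxy oxygen. The chair transition state, with the methyl of the (E)-allyl unit and the isopropenyl group pseudo-axial and the silyloxyethyl arm pseudo-equatorial, then joins C1 and C2 in the relative configuration that places vinyl and isopropenyl trans on the later ring. The C2-symmetric bis-sulfonamide on boron selects the enolate face and so fixes both centres at once.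

Step 5
Reactants: 9 (2R,3R)-3-{2-[(tert-butyldiphenylsilyl)oxy]ethyl}-3-methyl-2-(prop-1-en-2-yl)pent-4-enoic acid
Product: 10 (2R,3R)-3-{2-[(tert-butyldiphenylsilyl)oxy]ethyl}-3-methyl-2-(prop-1-en-2-yl)pent-4-en-1-ol
Conditions: LiAlH4, Et2O, 0 °C → rt
Reagents that add atoms: none
Why: Hydride reduction of a carboxylic acid to the primary alcohol; the silyl ether and the isolated alkenes are inert and the mixture is never heated, so the hexa-1,5-diene should not rearrange.

Step 6
Reactants: 10 (2R,3R)-3-{2-[(tert-butyldiphenylsilyl)oxy]ethyl}-3-methyl-2-(prop-1-en-2-yl)pent-4-en-1-ol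
Product: 11 (2R,3R)-3-ethenyl-3-methyl-2-(prop-1-en-2-yl)pentane-1,5-diol
Conditions: Bu4NF, THF, rt
Reagents that add atoms: none
Why: Fluoride cleavage of a primary silyl ether; no other group in 10 responds to fluoride.

Step 7
Reactants: 11 (2R,3R)-3-ethenyl-3-methyl-2-(prop-1-en-2-yl)pentane-1,5-diol
Product: 12 (3R,4R)-3-(2-iodoethyl)-4-(iodomethyl)-3,5-dimethylhexa-1,5-diene
Conditions: I2, PPh3, imidazole, CH2Cl2, 0 °C → rt, dark
Reagents that add atoms: iodine, II
Why: Appel-type iodination of two primary alcohols through alkoxyphosphonium ions; the reagent is used in excess and added to the diol at 0 °C so that each hydroxyl is activated before it can attack the other arm.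

Step 8
Reactants: 12 (3R,4R)-3-(2-iodoethyl)-4-(iodomethyl)-3,5-dimethylhexa-1,5-diene; 13 tert-butyl acetate
Product: 17 tert-butyl (1S,3R,4R)-4-ethenyl-4-methyl-3-(prop-1-en-2-yl)cyclohexane-1-carboxylate, via lithium enolate of tert-butyl acetate 14 (not isolated), via acyclic iodo ester 15 (not isolated), via C4-epimeric ester mixture 16 (not isolated)
Conditions: 13, LiN(i-Pr)2, THF, −78 °C; 12, DMPU, −78 → −20 °C; LiN(i-Pr)2, −78 °C → rt; then t-BuOH, KOt-Bu (cat.), 40 °C
Reagents that add atoms: none
Why: LiN(i-Pr)2 turns 13 into enolate 14, which displaces iodide by SN2 at the less hindered 2-iodoethyl arm to form C4–C5 and give 15. A second portion of base regenerates an ester enolate, which attacks the β-branched iodomethyl carbon intramolecularly to form C3–C4 and close the cyclohexane in the 6-exo-tet mode. The closest known reaction type is the cycloalkylation of ester and malonate enolates with α,ω-dihalides to cycloalkanecarboxylates. C4 is formed as mixture 16 and is then the only acidic centre, so KOt-Bu in t-BuOH equilibrates it through the ester enolate. In the chair fixed by C1 and C2 (isopropenyl and vinyl equatorial, methyl axial) the equatorial ester, cis to the isopropenyl group, avoids the syn-axial hydrogens at C2 and C6, so C4 is controlled thermodynamically by C2. Ring closure rather than a second intermolecular alkylation should follow from the large rate difference between the two iodides and from using one equivalent of 14. Substitution rather than E2 at the iodomethyl group, whose β-hydrogen is allylic, should follow from generating each enolate at −78 °C so that no free amide base remains on warming. C1 and C2 carry no acidic hydrogen and are untouched.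

Step 9
Reactants: 17 tert-butyl (1S,3R,4R)-4-ethenyl-4-methyl-3-(prop-1-en-2-yl)cyclohexane-1-carboxylate
Product: 18 (1S,3R,4R)-4-ethenyl-4-methyl-3-(prop-1-en-2-yl)cyclohexane-1-carbaldehyde
Conditions: i-Bu2AlH (1.1 equiv), toluene, −78 °C; MeOH, then aq. KNaC4H4O6
Reagents that add atoms: none
Why: Partial reduction of an ester with i-Bu2AlH; the crowded aluminium hemiacetal of a tert-butyl ester should persist at −78 °C and release the aldehyde only on work-up. The neutral work-up avoids equilibration at C4, where an aldehyde has a weaker equatorial preference than the ester.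

Step 10
Reactants: 18 (1S,3R,4R)-4-ethenyl-4-methyl-3-(prop-1-en-2-yl)cyclohexane-1-carbaldehyde
Product: 19 (1R,2R,4S)-4-(2,2-dibromoethenyl)-1-ethenyl-1-methyl-2-(prop-1-en-2-yl)cyclohexane
Conditions: CBr4, PPh3, CH2Cl2, 0 °C
Reagents that add atoms: carbon tetrabromide, BrC(Br)(Br)Br
Why: First stage of the Corey–Fuchs homologation, a Wittig-type dibromo-olefination under non-basic conditions; it is preferred to a diazophosphonate homologation in basic methanol because C4 stays configurationally fixed.

Step 11
Reactants: 20 methyl (2S)-oxirane-2-carboxylate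
Product: 21 2-[(2S)-oxiran-2-yl]propan-2-ol
Conditions: MeMgBr (2.2 equiv), Et2O/THF, −78 → −20 °C; aq. NH4Cl
Reagents that add atoms: methylmagnesium bromide, C[Mg]Br
Why: Double Grignard addition to the ester carbonyl, which is far faster at low temperature than opening of the epoxide; the stereocentre is not involved and keeps its configuration.

Step 12
Reactants: 21 2-[(2S)-oxiran-2-yl]propan-2-ol
Product: 22 triethyl({2-[(2S)-oxiran-2-yl]propan-2-yl}oxy)silane
Conditions: Et3SiCl, imidazole, DMAP (cat.), DMF, rt
Reagents that add atoms: chlorotriethylsilane, CC[Si](Cl)(CC)CC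
Why: Silylation of a tertiary alcohol under nucleophilic catalysis; the triethylsilyl ether blocks Payne rearrangement and keeps the C12 oxygen out of the later silyl tether.

Step 13
Reactants: 19 (1R,2R,4S)-4-(2,2-dibromoethenyl)-1-ethenyl-1-methyl-2-(prop-1-en-2-yl)cyclohexane; 22 triethyl({2-[(2S)-oxiran-2-yl]propan-2-yl}oxy)silane
Product: 24 (3S)-6-[(1S,3R,4R)-4-ethenyl-4-methyl-3-(prop-1-en-2-yl)cyclohexyl]-2-methyl-2-[(triethylsilyl)oxy]hex-5-yn-3-ol, via lithium acetylide 23 (not isolated)
Conditions: n-BuLi (2.1 equiv), THF, −78 → −20 °C; then BF3·OEt2, 22, −78 °C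
Reagents that add atoms: none
Why: Second stage of the Corey–Fuchs sequence (bromine–lithium exchange, Fritsch–Buttenberg–Wiechell shift, deprotonation) gives acetylide 23, which is used directly in a BF3-promoted alkynylation of the terminal epoxide. Attack occurs at the unhindered methylene, so C11 keeps the (S) configuration of 22 and the C9–C10 bond is formed.

Step 14
Reactants: 24 (3S)-6-[(1S,3R,4R)-4-ethenyl-4-methyl-3-(prop-1-en-2-yl)cyclohexyl]-2-methyl-2-[(triethylsilyl)oxy]hex-5-yn-3-ol
Product: 26 (6S)-3-[(1S,3R,4R)-4-ethenyl-4-methyl-3-(prop-1-en-2-yl)cyclohexyl]-2,2-dimethyl-6-{2-[(triethylsilyl)oxy]propan-2-yl}-5,6-dihydro-2H-1,2-oxasiline, via dimethylsilyl ether 25 (not isolated)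
Conditions: (HMe2Si)2NH, neat, 60 °C; evaporate; [Cp*Ru(MeCN)3]PF6 (cat.), CH2Cl2, 0 °C → rt
Reagents that add atoms: 1,1,3,3-tetramethyldisilazane, C[SiH](C)N[SiH](C)C
Why: Silylation gives the Si–H ether 25, and [Cp*Ru(MeCN)3]PF6 adds Si–H across the alkyne in trans fashion. This is the [Cp*Ru(MeCN)3]PF6-catalysed intramolecular hydrosilylation of homopropargylic silyl ethers, which takes the 6-endo-dig course, so silicon ends on C7 cis to C10. The catalyst is not expected to hydrosilylate the vinyl or isopropenyl groups.

Step 15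
Reactants: 26 (6S)-3-[(1S,3R,4R)-4-ethenyl-4-methyl-3-(prop-1-en-2-yl)cyclohexyl]-2,2-dimethyl-6-{2-[(triethylsilyl)oxy]propan-2-yl}-5,6-dihydro-2H-1,2-oxasiline
Product: 28 (3S,5Z)-6-[(1S,3R,4R)-4-ethenyl-4-methyl-3-(prop-1-en-2-yl)cyclohexyl]-6-iodo-2-methyl-2-[(triethylsilyl)oxy]hex-5-en-3-ol, via O-silylated vinyl iodide 27 (not isolated)
Conditions: N-iodosuccinimide, 2,6-lutidine, (CF3)2CHOH, 0 °C; then K2CO3, MeOH, rt
Reagents that add atoms: N-iodosuccinimide, O=C1CCC(=O)N1I
Why: Electrophilic ipso-iododesilylation of an alkenylsilane: iodonium attacks C7, the β-silyl cation gives up silicon to the solvent, and C–Si is replaced by C–I with retention, so iodine is cis to C10. The cold, buffered, short reaction is meant to favour the silicon-activated olefin over the vinyl and isopropenyl groups, and methanolysis then frees the C11 hydroxyl.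

Step 16
Reactants: 28 (3S,5Z)-6-[(1S,3R,4R)-4-ethenyl-4-methyl-3-(prop-1-en-2-yl)cyclohexyl]-6-iodo-2-methyl-2-[(triethylsilyl)oxy]hex-5-en-3-ol
Product: 29 (6S)-3-[(1S,3R,4R)-4-ethenyl-4-methyl-3-(prop-1-en-2-yl)cyclohexyl]-6-{2-[(triethylsilyl)oxy]propan-2-yl}-5,6-dihydro-2H-pyran-2-one
Conditions: CO (1 atm), PdCl2(PPh3)2 (cat.), Et3N, THF, 50 °C
Reagents that add atoms: carbon monoxide, [C-]#[O+]
Why: Carbonylative lactonisation catalysed by PdCl2(PPh3)2: oxidative addition into the vinyl iodide with retention, CO insertion, and capture of the acyl-palladium by the cis-placed C11 hydroxyl form the C7–C8 bond and the six-membered lactone. The ring fixes C8 cis to C10.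

Step 17
Reactants: 29 (6S)-3-[(1S,3R,4R)-4-ethenyl-4-methyl-3-(prop-1-en-2-yl)cyclohexyl]-6-{2-[(triethylsilyl)oxy]propan-2-yl}-5,6-dihydro-2H-pyran-2-one
Product: 30 (2Z,5S)-2-[(1S,3R,4R)-4-ethenyl-4-methyl-3-(prop-1-en-2-yl)cyclohexyl]-6-methyl-6-[(triethylsilyl)oxy]hept-2-ene-1,5-diol
Conditions: i-Bu2AlH (excess), CH2Cl2, −78 → 0 °C
Reagents that add atoms: none
Why: 1,2-Reduction of an α,β-unsaturated lactone through the lactol to the allylic diol; i-Bu2AlH does not reduce the conjugated double bond, so the Z geometry is kept.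

Step 18
Reactants: 30 (2Z,5S)-2-[(1S,3R,4R)-4-ethenyl-4-methyl-3-(prop-1-en-2-yl)cyclohexyl]-6-methyl-6-[(triethylsilyl)oxy]hept-2-ene-1,5-diol
Product: 31 (2Z,5S)-2-[(1S,3R,4R)-4-ethenyl-4-methyl-3-(prop-1-en-2-yl)cyclohexyl]-5-hydroxy-6-methyl-6-[(triethylsilyl)oxy]hept-2-en-1-yl acetate
Conditions: Ac2O (1.1 equiv), 2,4,6-collidine, CH2Cl2, −20 → 0 °C
Reagents that add atoms: acetic anhydride, CC(=O)OC(C)=O
Why: Selective acylation of the primary allylic alcohol; the C11 hydroxyl is secondary and flanked by the silylated quaternary C12, so it should react much more slowly with one equivalent of anhydride and a hindered base.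

Step 19
Reactants: 31 (2Z,5S)-2-[(1S,3R,4R)-4-ethenyl-4-methyl-3-(prop-1-en-2-yl)cyclohexyl]-5-hydroxy-6-methyl-6-[(triethylsilyl)oxy]hept-2-en-1-yl acetate
Product: 32 (2Z,5S)-2-[(1S,3R,4R)-4-ethenyl-4-methyl-3-(prop-1-en-2-yl)cyclohexyl]-5,6-dihydroxy-6-methylhept-2-en-1-yl acetate
Conditions: HF·pyridine, pyridine/THF, 0 °C → rt
Reagents that add atoms: none
Why: Buffered fluoride cleavage of the tertiary triethylsilyl ether; the medium is neither basic enough to move or cleave the acetate nor acidic enough to ionise the allylic or tertiary C–O bonds.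

## Compound list

1 | but-3-yn-1-ol | C#CCCO | starting material
2 | tert-butyl(but-3-yn-1-yloxy)diphenylsilane | C#CCCO[Si](c1ccccc1)(c1ccccc1)C(C)(C)C | intermediate
3 | {(1E)-4-[(tert-butyldiphenylsilyl)oxy]-2-methylbut-1-en-1-yl}dimethylalane | C[Al](C)/C=C(\C)CCO[Si](c1ccccc1)(c1ccccc1)C(C)(C)C | intermediate
4 | lithium butyl{(1E)-4-[(tert-butyldiphenylsilyl)oxy]-2-methylbut-1-en-1-yl}dimethylalanate | [Li+].CCCC[Al-](C)(C)/C=C(\C)CCO[Si](c1ccccc1)(c1ccccc1)C(C)(C)C | intermediate
5 | (2E)-5-[(tert-butyldiphenylsilyl)oxy]-3-methylpent-2-en-1-ol | OC/C=C(\C)CCO[Si](c1ccccc1)(c1ccccc1)C(C)(C)C | intermediate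
6 | 3-methylbut-3-enoic acid | CC(=C)CC(=O)O | starting material
7 | (2E)-5-[(tert-butyldiphenylsilyl)oxy]-3-methylpent-2-en-1-yl 3-methylbut-3-enoate | C=C(C)CC(=O)OC/C=C(\C)CCO[Si](c1ccccc1)(c1ccccc1)C(C)(C)C | intermediate
8 | (4S,5S)-2-{[(1Z)-1-({(2E)-5-[(tert-butyldiphenylsilyl)oxy]-3-methylpent-2-en-1-yl}oxy)-3-methylbuta-1,3-dien-1-yl]oxy}-1,3-bis{[3,5-bis(trifluoromethyl)phenyl]sulfonyl}-4,5-diphenyl-1,3,2-diazaborolidine (isopropenyl cis to the allyloxy group) | C=C(C)/C=C(/OB1N(S(=O)(=O)c2cc(C(F)(F)F)cc(C(F)(F)F)c2)[C@@H](c2ccccc2)[C@H](c2ccccc2)N1S(=O)(=O)c1cc(C(F)(F)F)cc(C(F)(F)F)c1)OC/C=C(\C)CCO[Si](c1ccccc1)(c1ccccc1)C(C)(C)C | intermediate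
9 | (2R,3R)-3-{2-[(tert-butyldiphenylsilyl)oxy]ethyl}-3-methyl-2-(prop-1-en-2-yl)pent-4-enoic acid | C=C[C@@](C)(CCO[Si](c1ccccc1)(c1ccccc1)C(C)(C)C)[C@H](C(=O)O)C(=C)C | intermediate
10 | (2R,3R)-3-{2-[(tert-butyldiphenylsilyl)oxy]ethyl}-3-methyl-2-(prop-1-en-2-yl)pent-4-en-1-ol | C=C[C@@](C)(CCO[Si](c1ccccc1)(c1ccccc1)C(C)(C)C)[C@H](CO)C(=C)C | intermediate
11 | (2R,3R)-3-ethenyl-3-methyl-2-(prop-1-en-2-yl)pentane-1,5-diol | C=C[C@@](C)(CCO)[C@H](CO)C(=C)C | intermediate
12 | (3R,4R)-3-(2-iodoethyl)-4-(iodomethyl)-3,5-dimethylhexa-1,5-diene | C=C[C@@](C)(CCI)[C@H](CI)C(=C)C | intermediate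
13 | tert-butyl acetate | CC(=O)OC(C)(C)C | starting material
14 | lithium 1-tert-butoxyethen-1-olate | [Li+].[O-]C(=C)OC(C)(C)C | intermediate
15 | tert-butyl (5R,6R)-5-ethenyl-6-(iodomethyl)-5,7-dimethyloct-7-enoate | C=C[C@@](C)(CCCC(=O)OC(C)(C)C)[C@H](CI)C(=C)C | intermediate
16 | tert-butyl (3R,4R)-4-ethenyl-4-methyl-3-(prop-1-en-2-yl)cyclohexane-1-carboxylate, mixture of C1 epimers | C=C[C@@]1(C)CCC(C(=O)OC(C)(C)C)C[C@@H]1C(=C)C | intermediate
17 | tert-butyl (1S,3R,4R)-4-ethenyl-4-methyl-3-(prop-1-en-2-yl)cyclohexane-1-carboxylate | C=C[C@@]1(C)CC[C@H](C(=O)OC(C)(C)C)C[C@@H]1C(=C)C | intermediate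
18 | (1S,3R,4R)-4-ethenyl-4-methyl-3-(prop-1-en-2-yl)cyclohexane-1-carbaldehyde | C=C[C@@]1(C)CC[C@H](C=O)C[C@@H]1C(=C)C | intermediate
19 | (1R,2R,4S)-4-(2,2-dibromoethenyl)-1-ethenyl-1-methyl-2-(prop-1-en-2-yl)cyclohexane | C=C[C@@]1(C)CC[C@H](C=C(Br)Br)C[C@@H]1C(=C)C | intermediate
20 | methyl (2S)-oxirane-2-carboxylate | COC(=O)[C@@H]1CO1 | starting material
21 | 2-[(2S)-oxiran-2-yl]propan-2-ol | CC(C)(O)[C@@H]1CO1 | intermediate
22 | triethyl({2-[(2S)-oxiran-2-yl]propan-2-yl}oxy)silane | CC[Si](CC)(CC)OC(C)(C)[C@@H]1CO1 | intermediate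
23 | lithium [(1S,3R,4R)-4-ethenyl-4-methyl-3-(prop-1-en-2-yl)cyclohexyl]ethynide | C=C[C@@]1(C)CC[C@H](C#C[Li])C[C@@H]1C(=C)C | intermediate
24 | (3S)-6-[(1S,3R,4R)-4-ethenyl-4-methyl-3-(prop-1-en-2-yl)cyclohexyl]-2-methyl-2-[(triethylsilyl)oxy]hex-5-yn-3-ol | C=C[C@@]1(C)CC[C@H](C#CC[C@H](O)C(C)(C)O[Si](CC)(CC)CC)C[C@@H]1C(=C)C | intermediate
25 | ({(3S)-6-[(1S,3R,4R)-4-ethenyl-4-methyl-3-(prop-1-en-2-yl)cyclohexyl]-2-methyl-2-[(triethylsilyl)oxy]hex-5-yn-3-yl}oxy)dimethylsilane | C=C[C@@]1(C)CC[C@H](C#CC[C@H](O[SiH](C)C)C(C)(C)O[Si](CC)(CC)CC)C[C@@H]1C(=C)C | intermediate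
26 | (6S)-3-[(1S,3R,4R)-4-ethenyl-4-methyl-3-(prop-1-en-2-yl)cyclohexyl]-2,2-dimethyl-6-{2-[(triethylsilyl)oxy]propan-2-yl}-5,6-dihydro-2H-1,2-oxasiline | C=C[C@@]1(C)CC[C@H](C2=CC[C@@H](C(C)(C)O[Si](CC)(CC)CC)O[Si]2(C)C)C[C@@H]1C(=C)C | intermediate
27 | ({(3S,5Z)-6-[(1S,3R,4R)-4-ethenyl-4-methyl-3-(prop-1-en-2-yl)cyclohexyl]-6-iodo-2-methyl-2-[(triethylsilyl)oxy]hex-5-en-3-yl}oxy)[(1,1,1,3,3,3-hexafluoropropan-2-yl)oxy]dimethylsilane | C=C[C@@]1(C)CC[C@H](/C(I)=C/C[C@H](O[Si](C)(C)OC(C(F)(F)F)C(F)(F)F)C(C)(C)O[Si](CC)(CC)CC)C[C@@H]1C(=C)C | intermediate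
28 | (3S,5Z)-6-[(1S,3R,4R)-4-ethenyl-4-methyl-3-(prop-1-en-2-yl)cyclohexyl]-6-iodo-2-methyl-2-[(triethylsilyl)oxy]hex-5-en-3-ol | C=C[C@@]1(C)CC[C@H](/C(I)=C/C[C@H](O)C(C)(C)O[Si](CC)(CC)CC)C[C@@H]1C(=C)C | intermediate
29 | (6S)-3-[(1S,3R,4R)-4-ethenyl-4-methyl-3-(prop-1-en-2-yl)cyclohexyl]-6-{2-[(triethylsilyl)oxy]propan-2-yl}-5,6-dihydro-2H-pyran-2-one | C=C[C@@]1(C)CC[C@H](C2=CC[C@@H](C(C)(C)O[Si](CC)(CC)CC)OC2=O)C[C@@H]1C(=C)C | intermediate
30 | (2Z,5S)-2-[(1S,3R,4R)-4-ethenyl-4-methyl-3-(prop-1-en-2-yl)cyclohexyl]-6-methyl-6-[(triethylsilyl)oxy]hept-2-ene-1,5-diol | C=C[C@@]1(C)CC[C@H](/C(CO)=C/C[C@H](O)C(C)(C)O[Si](CC)(CC)CC)C[C@@H]1C(=C)C | intermediate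
31 | (2Z,5S)-2-[(1S,3R,4R)-4-ethenyl-4-methyl-3-(prop-1-en-2-yl)cyclohexyl]-5-hydroxy-6-methyl-6-[(triethylsilyl)oxy]hept-2-en-1-yl acetate | C=C[C@@]1(C)CC[C@H](/C(=C/C[C@H](O)C(C)(C)O[Si](CC)(CC)CC)COC(C)=O)C[C@@H]1C(=C)C | intermediate
32 | (2Z,5S)-2-[(1S,3R,4R)-4-ethenyl-4-methyl-3-(prop-1-en-2-yl)cyclohexyl]-5,6-dihydroxy-6-methylhept-2-en-1-yl acetate | C=C[C@@]1(C)CC[C@H](/C(=C/C[C@H](O)C(C)(C)O)COC(C)=O)C[C@@H]1C(=C)C | target

## Step count and least certain steps

Total: 19 steps. Longest linear sequence: 17 steps (steps 1 to 10 and 13 to 19, from but-3-yn-1-ol 1); the epoxide branch (steps 11 and 12) adds two.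

**Step 8 (key step).** Three things may go wrong:
- elimination at the iodomethyl group, whose β-hydrogen is allylic, instead of the ring-closing substitution;
- intermolecular double alkylation or oligomerisation if the first alkylation is not selective for the iodoethyl arm;
- incomplete stereocontrol at C4, because the equatorial preference of an alkoxycarbonyl group is only moderate.

Fallback: from diiodide 12, double alkylation of dimethyl malonate (NaH, THF/DMF, rt to 50 °C), a softer and much less basic nucleophile, should give dimethyl (3R,4R)-4-ethenyl-4-methyl-3-(prop-1-en-2-yl)cyclohexane-1,1-dicarboxylate F1. Krapcho demethoxycarbonylation (LiCl, wet DMSO, 150 °C; the cyclic divinylcyclohexane tolerates this, unlike the acyclic dienes) and equilibration with NaOMe in MeOH should give methyl (1S,3R,4R)-4-ethenyl-4-methyl-3-(prop-1-en-2-yl)cyclohexane-1-carboxylate F2. Reduction of F2 with i-Bu2AlH at −78 °C returns to the route at aldehyde 18.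

**Step 4.** The enolisation may lose control of enolate geometry, which would erode the C1/C2 relationship, or the controller may give insufficient or opposite facial selection. The stoichiometric bromoborane may also attack the silyl ether. Fallback: from ester 7, a reagent-free Ireland–Claisen rearrangement and a resolution. LiN(i-Pr)2 in THF at −78 °C followed by Me3SiCl should give the kinetic trimethylsilyl ketene acetal of 7 with the isopropenyl group cis to the allyloxy group F3. Warming to rt should give the racemic trimethylsilyl (2R*,3R*)-3-{2-[(tert-butyldiphenylsilyl)oxy]ethyl}-3-methyl-2-(prop-1-en-2-yl)pent-4-enoate F4, and aqueous work-up should give the racemic (2R*,3R*) acid F5. Crystallisation with the appropriate enantiomer of 1-phenylethylamine is intended to give the 1-phenylethylammonium salt of the (2R,3R) acid F6, and acidification of F6 returns to the route at acid 9.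

**Step 7.** The diol may close to a tetrahydropyran by attack of one hydroxyl on the activated other arm, a process helped by the quaternary centre in the tether. Fallback: from diol 11, mesylation of both hydroxyls (MeSO2Cl, Et3N, CH2Cl2, 0 °C) should give (2R,3R)-3-ethenyl-3-methyl-2-(prop-1-en-2-yl)pentane-1,5-diyl dimethanesulfonate F7. A Finkelstein exchange (NaI, butan-2-one, 70 °C) returns to the route at diiodide 12.

**Step 9.** The hindered ester may react sluggishly, so that warming leads to over-reduction, or the hemiacetal may collapse early with the same result. Fallback: from ester 17, full reduction with LiAlH4 (Et2O, 0 °C) should give [(1S,3R,4R)-4-ethenyl-4-methyl-3-(prop-1-en-2-yl)cyclohexyl]methanol F8. Oxidation of F8 with Dess–Martin periodinane buffered with NaHCO3 returns to the route at aldehyde 18.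

**Step 15.** The iodonium source may attack the isopropenyl or vinyl group in competition with the alkenylsilane, or the alkoxysilane may react slowly and lose geometric purity. Fallback: from siloxane 26, ring opening with MeLi (THF, −78 → 0 °C) should give the alkenyltrimethylsilane (3S,5Z)-6-[(1S,3R,4R)-4-ethenyl-4-methyl-3-(prop-1-en-2-yl)cyclohexyl]-2-methyl-2-[(triethylsilyl)oxy]-6-(trimethylsilyl)hex-5-en-3-ol F9, the substrate class for which iododesilylation is best established. Treatment of F9 with N-iodosuccinimide in the less activating MeCN/ClCH2CN at 0 °C returns to the route at vinyl iodide 28.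

## Further compounds

F1 | step 8 | dimethyl (3R,4R)-4-ethenyl-4-methyl-3-(prop-1-en-2-yl)cyclohexane-1,1-dicarboxylate | C=C[C@@]1(C)CCC(C(=O)OC)(C(=O)OC)C[C@@H]1C(=C)C
F2 | step 8 | methyl (1S,3R,4R)-4-ethenyl-4-methyl-3-(prop-1-en-2-yl)cyclohexane-1-carboxylate | C=C[C@@]1(C)CC[C@H](C(=O)OC)C[C@@H]1C(=C)C
F3 | step 4 | tert-butyl{[(3E)-3-methyl-5-({(1E)-3-methyl-1-[(trimethylsilyl)oxy]buta-1,3-dien-1-yl}oxy)pent-3-en-1-yl]oxy}diphenylsilane (isopropenyl cis to the allyloxy group) | C=C(C)/C=C(/O[Si](C)(C)C)OC/C=C(\C)CCO[Si](c1ccccc1)(c1ccccc1)C(C)(C)C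
F4 | step 4 | racemic trimethylsilyl (2R*,3R*)-3-{2-[(tert-butyldiphenylsilyl)oxy]ethyl}-3-methyl-2-(prop-1-en-2-yl)pent-4-enoate | C=C[C@@](C)(CCO[Si](c1ccccc1)(c1ccccc1)C(C)(C)C)[C@H](C(=O)O[Si](C)(C)C)C(=C)C.C=C[C@](C)(CCO[Si](c1ccccc1)(c1ccccc1)C(C)(C)C)[C@@H](C(=O)O[Si](C)(C)C)C(=C)C
F5 | step 4 | racemic (2R*,3R*)-3-{2-[(tert-butyldiphenylsilyl)oxy]ethyl}-3-methyl-2-(prop-1-en-2-yl)pent-4-enoic acid | C=C[C@@](C)(CCO[Si](c1ccccc1)(c1ccccc1)C(C)(C)C)[C@H](C(=O)O)C(=C)C.C=C[C@](C)(CCO[Si](c1ccccc1)(c1ccccc1)C(C)(C)C)[C@@H](C(=O)O)C(=C)C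
F6 | step 4 | 1-phenylethan-1-aminium (2R,3R)-3-{2-[(tert-butyldiphenylsilyl)oxy]ethyl}-3-methyl-2-(prop-1-en-2-yl)pent-4-enoate (the SMILES omits the configuration of the amine) | C=C[C@@](C)(CCO[Si](c1ccccc1)(c1ccccc1)C(C)(C)C)[C@H](C(=O)[O-])C(=C)C.CC([NH3+])c1ccccc1
F7 | step 7 | (2R,3R)-3-ethenyl-3-methyl-2-(prop-1-en-2-yl)pentane-1,5-diyl dimethanesulfonate | C=C[C@@](C)(CCOS(C)(=O)=O)[C@H](COS(C)(=O)=O)C(=C)C
F8 | step 9 | [(1S,3R,4R)-4-ethenyl-4-methyl-3-(prop-1-en-2-yl)cyclohexyl]methanol | C=C[C@@]1(C)CC[C@H](CO)C[C@@H]1C(=C)C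
F9 | step 15 | (3S,5Z)-6-[(1S,3R,4R)-4-ethenyl-4-methyl-3-(prop-1-en-2-yl)cyclohexyl]-2-methyl-2-[(triethylsilyl)oxy]-6-(trimethylsilyl)hex-5-en-3-ol | C=C[C@@]1(C)CC[C@H](/C(=C/C[C@H](O)C(C)(C)O[Si](CC)(CC)CC)[Si](C)(C)C)C[C@@H]1C(=C)C
A1 | alternative 1 | methyl 2-[(1R,6R)-1-methyl-2-oxo-6-(prop-1-en-2-yl)cyclohexyl]acetate | COC(=O)C[C@@]1(C)C(=O)CCC[C@@H]1C(C)=C
A2 | alternative 1 | 2-methylcyclohex-2-en-1-one | CC1=CCCCC1=O
A3 | alternative 1 | isopropenylmagnesium bromide | C=C(C)[Mg]Br
A4 | alternative 1 | methyl bromoacetate | COC(=O)CBr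
A5 | alternative 2 | ethyl (1S,6S)-3-[(tert-butyldimethylsilyl)oxy]-6-formyl-6-methylcyclohex-3-ene-1-carboxylate | O=C[C@@]1(C)CC=C(O[Si](C)(C)C(C)(C)C)C[C@@H]1C(=O)OCC
A6 | alternative 2 | tert-butyl(buta-1,3-dien-2-yloxy)dimethylsilane | C=CC(=C)O[Si](C)(C)C(C)(C)C
A7 | alternative 2 | ethyl (2E)-3-methyl-4-oxobut-2-enoate | CCOC(=O)/C=C(/C=O)C
A8 | alternative 3 | (6S)-3-[(1S,3R,4R)-4-ethenyl-4-methyl-3-(prop-1-en-2-yl)cyclohexyl]-6-{2-[(triethylsilyl)oxy]propan-2-yl}-5,6-dihydro-2H-pyran-2-one | C=C[C@@]1(C)CC[C@H](C2=CC[C@@H](C(C)(C)O[Si](CC)(CC)CC)OC2=O)C[C@@H]1C(=C)C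
A9 | alternative 3 | tert-butyl({2-[(1S,3R,4R)-4-ethenyl-4-methyl-3-(prop-1-en-2-yl)cyclohexyl]-1-methoxybuta-1,3-dien-1-yl}oxy)dimethylsilane | C=C[C@@]1(C)CC[C@H](C(C=C)=C(OC)O[Si](C)(C)C(C)(C)C)C[C@@H]1C(=C)C
A10 | alternative 3 | 2-methyl-2-[(triethylsilyl)oxy]propanal | CC(C)(C=O)O[Si](CC)(CC)CC
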